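**Strategy.** The seven-membered ring (ring B: C1, C5–C10) carries methyl groups at C1 and C8 and oxygen at C6, with quaternary C1 β and C5 α to that oxygen. The whole ring therefore maps onto achiral 3,6-dimethylcyclohepta-2,6-dienone, made in three steps by a furan–oxyallyl [4+3] cycloaddition. Everything rests on disconnecting C1–C2 and C5–C4: one copper-catalysed asymmetric vinyl conjugate addition, with aldol trapping of the aluminium enolate by isobutyraldehyde, installs both bonds and the C1/C5 stereocentres. The remaining enone is then deconjugated to the C8=C9 alkene, and ring A is closed late by Wacker oxidation and a C3–C4 aldol.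

Key step: step 4

**Remarks**
- Daucane numbering is used from step 4 on. Ring A is the cyclopentane (C1–C5), ring B the cycloheptane (C1, C5–C10); β is the face of ring B that carries the C1 methyl group.
- The target SMILES reads as 1β-Me, 2α-OAc, 4β-OH (4α-isopropyl), 5α-H (trans-fused), 6α-O-anisoyl, 8α,9α-epoxide (8β-Me).
- The two enone units of dienone 6 are exchanged by the twofold axis through the carbonyl group and are homotopic. The stereochemical task of the key step is therefore π-face selection. Configurations 6R,7S in 11 correspond to C1 and C5 of the target.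
- Assumption: the ligand antipode in step 4 is the one that gives 6R; the sense of induction has to be confirmed on the first run.
- Assumption: 1,1,3,3-tetrabromoacetone is purchased.

**Route**

Step 1
Reactants: 1 2,5-dimethylfuran; 2 1,1,3,3-tetrabromoacetone
Product: 4 (1R,5S)-1,5-dimethyl-8-oxabicyclo[3.2.1]oct-6-en-3-one (meso), via dibromo cycloadduct 3 (not isolated)
Conditions: Zn–Cu couple, THF, −10 °C → rt; then Zn–Cu couple, NH4Cl, MeOH, rt
Reagents that add atoms: none
Why: Zinc generates the dibromo-oxyallyl cation, which undergoes a [4+3] cycloaddition across C2/C5 of the electron-rich furan (its blocked α-positions suppress electrophilic substitution), and reductive debromination of the α-bromo ketone 3 then gives ketone 4, whose bridged framework allows only the cis (meso) arrangement.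

Step 2
Reactants: 4 (1R,5S)-1,5-dimethyl-8-oxabicyclo[3.2.1]oct-6-en-3-one
Product: 5 (1R,5S)-1,5-dimethyl-8-oxabicyclo[3.2.1]octan-3-one (meso)
Conditions: H2 (1 atm), Pd/C (10 wt % Pd on carbon), EtOAc, rt
Reagents that add atoms: none
Why: Heterogeneous catalytic hydrogenation saturates the strained disubstituted alkene without touching the ketone or the tertiary ether bridge, and no new stereocentre is formed.

Step 3
Reactants: 5 (1R,5S)-1,5-dimethyl-8-oxabicyclo[3.2.1]octan-3-one
Product: 6 3,6-dimethylcyclohepta-2,6-dien-1-one
Conditions: CF3SO3H (2.5 equiv), CH2Cl2, −20 → 0 °C; then aq. NaHCO3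
Reagents that add atoms: none
Why: Acid-promoted β-elimination opens the tertiary β-alkoxy ketone (retro-oxa-Michael) and dehydrates the resulting tertiary β-hydroxy ketone, the established way from hydrogenated furan–oxyallyl cycloadducts to cyclohepta-2,6-dienones, and in strong acid the O-protonated cross-conjugated dienone (a hydroxypentadienyl cation with two tertiary termini) is the thermodynamic sink.

Step 4
Reactants: 6 3,6-dimethylcyclohepta-2,6-dien-1-one; 7 vinylmagnesium bromide; 8 isobutyraldehyde
Product: 11 (6R,7S)-6-ethenyl-7-[(1S)-1-hydroxy-2-methylpropyl]-3,6-dimethylcyclohept-2-en-1-one, via dimethyl(vinyl)alane 9 (not isolated), via dimethylaluminium dienolate 10 (not isolated)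
Conditions: 7, Me2AlCl, Et2O–THF, 0 °C, then 1,4-dioxane, filtration; Cu(OTf)2 (5 mol %), (S)-BINOL N,N-bis[(R)-1-phenylethyl]phosphoramidite (10 mol %), 6, Et2O, −30 °C; then 8, −78 → −40 °C; aq. potassium sodium tartrate
Reagents that add atoms: none
Why: Transmetalation gives the mixed alane 9, and the chiral catalyst formed from Cu(OTf)2 and the phosphoramidite transfers its vinyl group to a β-carbon of 6 (alkene π-complexation, oxidative addition at the β-carbon, reductive elimination), creating quaternary C1 and the regiodefined dimethylaluminium enolate 10, which adds to 8 at C5 through a closed six-membered Zimmerman–Traxler transition state. The closest known reaction type is the copper-catalysed asymmetric conjugate addition of alkenylalanes to β-methylcycloalkenones with aldehyde capture of the aluminium enolate, together with enantioselective mono-addition to cross-conjugated cyclic dienones. No ring is closed. C1 is controlled by the ligand, since the homotopic enone units leave only a π-face to be chosen and attack on either unit gives the same 6R product; C5 is controlled by the neighbouring C1, the aldehyde approaching anti to the vinyl group, which as a planar substituent geminal to methyl should keep the pseudoaxial position in which it was delivered; the carbinol centre follows from the fixed E(O) geometry of the cyclic enolate (anti aldol). Mono-addition is needed and is secured by the substrate itself, because after the first addition the remaining enone is tied up as a dienolate until the aldehyde is added at −78 °C, where excess alane is consumed by the aldehyde. The vinyl-versus-methyl face discrimination at C5 is the least certain element and is the risk that the route concentrates in this step.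

Step 5
Reactants: 11 (6R,7S)-6-ethenyl-7-[(1S)-1-hydroxy-2-methylpropyl]-3,6-dimethylcyclohept-2-en-1-one
Product: 13 (6R,7S)-6-ethenyl-7-[(1S)-1-hydroxy-2-methylpropyl]-3,6-dimethylcyclohept-3-en-1-one, via dilithium alkoxide dienolate 12 (not isolated)
Conditions: LiN(i-Pr)2 (2.3 equiv), THF–DMPU, −78 °C; then AcOH, THF, −78 °C; cold neutral work-up, used crude
Reagents that add atoms: none
Why: Deconjugative protonation: the first equivalent of amide forms the C4 lithium alkoxide, which disfavours removal of the adjacent C5 proton, so the second equivalent removes a γ-proton at C9 (the γ-carbon cis to the carbonyl) to give the extended dienolate 12, and kinetic protonation of that dienolate at the α-carbon C7 leaves the C8=C9 alkene out of conjugation with C1, C5 and the carbinol centre untouched.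

Step 6
Reactants: 13 (6R,7S)-6-ethenyl-7-[(1S)-1-hydroxy-2-methylpropyl]-3,6-dimethylcyclohept-3-en-1-one
Product: 14 (1R,6R,7R)-6-ethenyl-7-[(1S)-1-hydroxy-2-methylpropyl]-3,6-dimethylcyclohept-3-en-1-ol
Conditions: Et2BOMe, THF–MeOH (4:1), −78 °C; NaBH4, −78 °C; then AcOH, MeOH co-evaporation
Reagents that add atoms: none
Why: Narasaka–Prasad reduction: the diethylboron chelate of the β-hydroxy ketone is reduced by external axial hydride attack to the 1,3-syn diol, which here means hydride delivery to the β-face of C6 so that the new C6 oxygen is α and trans to the C5 side chain (the all-equatorial dioxaborinane), while the low temperature prevents reconjugation of the alkene.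

Step 7
Reactants: 14 (1R,6R,7R)-6-ethenyl-7-[(1S)-1-hydroxy-2-methylpropyl]-3,6-dimethylcyclohept-3-en-1-ol; 15 4-methoxybenzoyl chloride
Product: 16 (1R,6R,7S)-6-ethenyl-7-[(1S)-1-hydroxy-2-methylpropyl]-3,6-dimethylcyclohept-3-en-1-yl 4-methoxybenzoate
Conditions: 15 (1.1 equiv), pyridine, DMAP (cat.), CH2Cl2, −20 → 0 °C
Reagents that add atoms: none
Why: Nucleophile-catalysed acylation is sterically discriminating, and the ring C6 hydroxyl (one CH2 neighbour) is far more accessible than the side-chain hydroxyl flanked by isopropyl and by the C5 methine next to quaternary C1, so the ester that the target needs at C6 is installed selectively and also serves as the C6 protecting group.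

Step 8
Reactants: 16 (1R,6R,7S)-6-ethenyl-7-[(1S)-1-hydroxy-2-methylpropyl]-3,6-dimethylcyclohept-3-en-1-yl 4-methoxybenzoate
Product: 17 (1R,6R,7R)-6-ethenyl-3,6-dimethyl-7-(2-methylpropanoyl)cyclohept-3-en-1-yl 4-methoxybenzoate
Conditions: Dess–Martin periodinane, NaHCO3, CH2Cl2, 0 °C → rt
Reagents that add atoms: none
Why: Buffered Dess–Martin oxidation converts the only remaining carbinol (secondary C4–OH) into the isopropyl ketone under conditions too mild to epimerise C5 or eliminate the β-aroyloxy group.

Step 9
Reactants: 17 (1R,6R,7R)-6-ethenyl-3,6-dimethyl-7-(2-methylpropanoyl)cyclohept-3-en-1-yl 4-methoxybenzoate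
Product: 18 (1R,6S,7R)-6-acetyl-3,6-dimethyl-7-(2-methylpropanoyl)cyclohept-3-en-1-yl 4-methoxybenzoate
Conditions: PdCl2 (0.2 equiv), CuCl, O2 (1 atm), DMF–H2O (7:1), rt
Reagents that add atoms: water, O
Why: Tsuji–Wacker oxidation: hydroxypalladation of the monosubstituted vinyl group at its internal carbon C2 (Markovnikov) turns the γ,δ-unsaturated ketone into the 1,4-diketone, while the trisubstituted C8=C9 alkene is inert under these conditions.

Step 10
Reactants: 18 (1R,6S,7R)-6-acetyl-3,6-dimethyl-7-(2-methylpropanoyl)cyclohept-3-en-1-yl 4-methoxybenzoate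
Product: 19 4β-hydroxy-2-oxodauc-8-en-6α-yl 4-methoxybenzoate (1β-methyl, 5α-H, trans-fused rings A/B)
Conditions: LiN(SiMe3)2 (1.05 equiv), THF, −78 → −40 °C; then AcOH, −78 °C
Reagents that add atoms: none
Why: Intramolecular aldol addition (5-enolexo-exo-trig): the amide removes a proton from the unhindered methyl group C3 (the only α-position of the C2 ketone and the kinetically favoured site), and the lithium enolate closes onto the C4 ketone to form trans-fused ring A with the isopropyl group on the α-face next to C5–H, away from the β C1 methyl and C6, so that the new tertiary hydroxyl is β, while the cold acidic quench prevents dehydration and β-elimination.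

Step 11
Reactants: 19 4β-hydroxy-2-oxodauc-8-en-6α-yl 4-methoxybenzoate
Product: 20 2α,4β-dihydroxydauc-8-en-6α-yl 4-methoxybenzoate
Conditions: Me4NBH(OAc)3, MeCN–AcOH (1:1), −20 °C
Reagents that add atoms: none
Why: Evans–Saksena reduction: the tertiary C4 hydroxyl exchanges onto the triacetoxyborohydride and delivers hydride intramolecularly to the β-face of the C2 ketone across ring A, giving the 1,3-anti (trans) diol with the C2 hydroxyl α, while the esters and the alkene are inert to this reagent.

Step 12
Reactants: 20 2α,4β-dihydroxydauc-8-en-6α-yl 4-methoxybenzoate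
Product: 21 2α-acetoxy-4β-hydroxydauc-8-en-6α-yl 4-methoxybenzoate
Conditions: Ac2O, pyridine, DMAP (cat.), CH2Cl2, 0 °C → rt
Reagents that add atoms: acetic anhydride, CC(=O)OC(C)=O
Why: Nucleophile-catalysed acetylation esterifies the secondary C2 hydroxyl only, because the tertiary C4 hydroxyl flanked by isopropyl and the ring fusion is unreactive under these mild conditions.

Step 13
Reactants: 21 2α-acetoxy-4β-hydroxydauc-8-en-6α-yl 4-methoxybenzoate
Product: 22 2α-acetoxy-8α,9α-epoxy-4β-hydroxydaucan-6α-yl 4-methoxybenzoate (CNP0317703.1)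
Conditions: mCPBA, NaHCO3, CH2Cl2, 0 °C
Reagents that add atoms: mCPBA, OOC(=O)c1cccc(Cl)c1
Why: Prilezhaev epoxidation: the peracid reacts at the only alkene, the electron-rich trisubstituted C8=C9 bond, from the α-face because the axial C1 methyl shields the β-face of trans-fused ring B and the C6 ester is equatorial, giving the 8α,9α-epoxide with the C8 methyl β.

**Compound list**

1 | 2,5-dimethylfuran | Cc1ccc(C)o1 | starting material
2 | 1,1,3,3-tetrabromoacetone | O=C(C(Br)Br)C(Br)Br | starting material
3 | 2,4-dibromo-1,5-dimethyl-8-oxabicyclo[3.2.1]oct-6-en-3-one (mixture of C2/C4 epimers) | C[C@@]12C(Br)C(=O)C(Br)[C@@](C)(O1)C=C2 | intermediate (not isolated)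
4 | (1R,5S)-1,5-dimethyl-8-oxabicyclo[3.2.1]oct-6-en-3-one (meso) | C[C@@]12CC(=O)C[C@@](C)(O1)C=C2 | intermediate
5 | (1R,5S)-1,5-dimethyl-8-oxabicyclo[3.2.1]octan-3-one (meso) | C[C@@]12CC(=O)C[C@@](C)(O1)CC2 | intermediate
6 | 3,6-dimethylcyclohepta-2,6-dien-1-one | CC1=CC(=O)C=C(C)CC1 | intermediate
7 | vinylmagnesium bromide | C=C[Mg]Br | starting material
8 | isobutyraldehyde | CC(C)C=O | starting material
9 | dimethyl(vinyl)alane | C=C[Al](C)C | intermediate (not isolated)
10 | dimethylaluminium (3R)-3-ethenyl-3,6-dimethylcyclohepta-1,6-dien-1-olate | C[Al](C)OC1=C[C@@](C)(C=C)CCC(C)=C1 | intermediate (not isolated)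
11 | (6R,7S)-6-ethenyl-7-[(1S)-1-hydroxy-2-methylpropyl]-3,6-dimethylcyclohept-2-en-1-one | O=C1C=C(C)CC[C@](C)(C=C)[C@H]1[C@@H](O)C(C)C | intermediate
12 | dilithium salt of 11: C4 lithium alkoxide and C6 lithium dienolate (C6=C7, C8=C9) | [Li]OC1=CC(C)=CC[C@](C)(C=C)[C@H]1[C@@H](O[Li])C(C)C | intermediate (not isolated)
13 | (6R,7S)-6-ethenyl-7-[(1S)-1-hydroxy-2-methylpropyl]-3,6-dimethylcyclohept-3-en-1-one | O=C1CC(C)=CC[C@](C)(C=C)[C@H]1[C@@H](O)C(C)C | intermediate
14 | (1R,6R,7R)-6-ethenyl-7-[(1S)-1-hydroxy-2-methylpropyl]-3,6-dimethylcyclohept-3-en-1-ol | O[C@@H]1CC(C)=CC[C@](C)(C=C)[C@H]1[C@@H](O)C(C)C | intermediate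
15 | 4-methoxybenzoyl chloride | COc1ccc(cc1)C(Cl)=O | starting material
16 | (1R,6R,7S)-6-ethenyl-7-[(1S)-1-hydroxy-2-methylpropyl]-3,6-dimethylcyclohept-3-en-1-yl 4-methoxybenzoate | COc1ccc(cc1)C(=O)O[C@@H]1CC(C)=CC[C@](C)(C=C)[C@H]1[C@@H](O)C(C)C | intermediate
17 | (1R,6R,7R)-6-ethenyl-3,6-dimethyl-7-(2-methylpropanoyl)cyclohept-3-en-1-yl 4-methoxybenzoate | COc1ccc(cc1)C(=O)O[C@@H]1CC(C)=CC[C@](C)(C=C)[C@H]1C(=O)C(C)C | intermediate
18 | (1R,6S,7R)-6-acetyl-3,6-dimethyl-7-(2-methylpropanoyl)cyclohept-3-en-1-yl 4-methoxybenzoate | COc1ccc(cc1)C(=O)O[C@@H]1CC(C)=CC[C@](C)(C(C)=O)[C@H]1C(=O)C(C)C | intermediate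
19 | 4β-hydroxy-2-oxodauc-8-en-6α-yl 4-methoxybenzoate (1β-Me, 4α-isopropyl, 5α-H) | COc1ccc(C(=O)O[C@@H]2CC(C)=CC[C@]3(C)C(=O)C[C@](O)(C(C)C)[C@@H]23)cc1 | intermediate
20 | 2α,4β-dihydroxydauc-8-en-6α-yl 4-methoxybenzoate | COc1ccc(C(=O)O[C@@H]2CC(C)=CC[C@]3(C)[C@H](O)C[C@](O)(C(C)C)[C@@H]23)cc1 | intermediate
21 | 2α-acetoxy-4β-hydroxydauc-8-en-6α-yl 4-methoxybenzoate | COc1ccc(C(=O)O[C@@H]2CC(C)=CC[C@]3(C)[C@H](OC(C)=O)C[C@](O)(C(C)C)[C@@H]23)cc1 | intermediate
22 | 2α-acetoxy-8α,9α-epoxy-4β-hydroxydaucan-6α-yl 4-methoxybenzoate (CNP0317703.1) | COc1ccc(C(=O)O[C@@H]2C[C@]3(C)O[C@@H]3C[C@]3(C)[C@H](OC(C)=O)C[C@](O)(C(C)C)[C@@H]23)cc1 | target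

**Totals.** Total step count: 13. Longest linear sequence: 13 steps (1 and 2 to 22).

**Steps most likely to fail**

Step 4 (key step). Methyl may transfer from the mixed alane in competition with vinyl, residual magnesium salts may erode the enantioselectivity, and capture of the hindered aluminium enolate by the aldehyde may be slow or poorly face-selective at C5. The fallback sets out from 6 and comes back at 11, separating the two bond formations. Copper-catalysed conjugate addition of [1-(trimethylsilyl)ethenyl]diisobutylalane (from ethynyltrimethylsilane and i-Bu2AlH; catalyst from Cu(OTf)2 and a chiral sulfonate-bearing imidazolinium salt as N-heterocyclic carbene precursor) with aqueous quench should give (S)-3,6-dimethyl-6-[1-(trimethylsilyl)ethenyl]cyclohept-2-en-1-one F1. Protodesilylation (CF3CO2H, CH2Cl2, 0 °C) should give (S)-6-ethenyl-3,6-dimethylcyclohept-2-en-1-one F2. Soft enolisation at C5 with (c-C6H11)2BCl/Et3N and addition of the resulting E-boron enolate to 8 (anti-selective boron aldol) then returns 11.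

Step 5. The amide may remove the C5 proton (loss of the C5 configuration), the lithium alkoxide may undergo retro-aldol cleavage, or the β,γ-enone may reconjugate during isolation.

Step 10. Proton transfer may generate the C5 enolate, which would expel the C6 aroyloxy group; the aldol may dehydrate to the cyclopentenone; or the ester may shift to the new tertiary alkoxide. The fallback sets out from 18 and comes back at 19 and avoids basic alkoxides altogether. Soft enolisation of the methyl ketone (Me3SiOTf, Et3N, CH2Cl2, −78 °C) should give the trimethylsilyl enol ether of the acetyl group of 18 F3. An intramolecular Mukaiyama aldol addition (TiCl4, CH2Cl2, −78 °C, aqueous work-up) then closes C3–C4 and returns 19.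

**Further compounds**

F1 | step 4 | (S)-3,6-dimethyl-6-[1-(trimethylsilyl)ethenyl]cyclohept-2-en-1-one | O=C1C=C(C)CC[C@](C)(C(=C)[Si](C)(C)C)C1
F2 | step 4 | (S)-6-ethenyl-3,6-dimethylcyclohept-2-en-1-one | O=C1C=C(C)CC[C@](C)(C=C)C1
F3 | step 10 | trimethylsilyl enol ether of the acetyl group of 18 | COc1ccc(cc1)C(=O)O[C@@H]1CC(C)=CC[C@](C)(C(=C)O[Si](C)(C)C)[C@H]1C(=O)C(C)C
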